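**Plan**

- Retrosynthesis (chain numbered C1 = benzylic carbon to C8): the phenol and the two acetates go back to a benzyl ether and two silyl ethers. The Ar–C1 bond is cut to an aryl Grignard reagent and a C1 acyl group, and the C6–C7 bond to an ethylidene ylide and a C6 aldehyde. The C1 acyl / C6 carbinol pair is traced to the C1–C6 ring bond of a ketone.
- Enabling feature: C1–C6 with syn oxygens on C3 and C5 is the carbon set of cis-3,5-dioxygenated cyclohexanone. This six-membered ring is meso (mirror plane through C1=O and C4), its carbonyl carbon C1 is bonded to both C2 and C6, and it comes from flat phloroglucinol.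
- Forward: the cyclohexane ring is made by arene hydrogenation, expanded to a seven-membered lactone by oxygen insertion into C1–C6, then opened. The chain is extended at C6 (C7–C8) first and the aryl group is joined at C1 second.
- Stereochemistry: the syn relationship comes from all-cis hydrogenation of the arene. The absolute (3S,5R) pattern comes from the chiral catalyst selecting one of the two enantiotopic C–C bonds of the meso ketone. No later step makes or breaks a bond at C3 or C5.

Key step: step 4

Assumption: the sense of induction of the Sc(III)/N,N′-dioxide catalyst on ketone 4 is not predicted here; both ligand antipodes are accessible from L- or D-amino acids, and the one that gives the (4R,6S)-lactone is used.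
Remark: compounds 17–19 are carried as mixtures of C1 epimers, since C1 becomes a CH2 group in step 14.

**Route**

Step 1
Reactants: 1 phloroglucinol
Product: 2 all-cis-cyclohexane-1,3,5-triol
Conditions: H2 (100 bar), 5% Rh/Al2O3, EtOH, 60 °C
Reagents that add atoms: none
Why: Heterogeneous arene hydrogenation delivers all six hydrogens from the catalyst face, so the three carbinol centres should emerge all-cis, rhodium on alumina being chosen to limit C–O hydrogenolysis.

Step 2
Reactants: 2 all-cis-cyclohexane-1,3,5-triol
Product: 3 all-cis-3,5-bis[(tert-butyldimethylsilyl)oxy]cyclohexan-1-ol (meso)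
Conditions: TBSCl (2.1 equiv), imidazole, DMF, 0 °C → rt
Reagents that add atoms: tert-butyldimethylsilyl chloride, CC(C)(C)[Si](C)(C)Cl
Why: The three hydroxyls are symmetry-equivalent, so imidazole-mediated silylation with two equivalents of silyl chloride can give only one bis-ether, the mono- and tris-ethers formed alongside being separable and recyclable.

Step 3
Reactants: 3 all-cis-3,5-bis[(tert-butyldimethylsilyl)oxy]cyclohexan-1-ol
Product: 4 (3R,5S)-3,5-bis[(tert-butyldimethylsilyl)oxy]cyclohexan-1-one (cis, meso)
Conditions: Dess–Martin periodinane, NaHCO3, CH2Cl2, 0 °C → rt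
Reagents that add atoms: none
Why: Dess–Martin oxidation of the secondary alcohol runs under buffered, non-basic conditions, which should spare the β-silyloxy groups from elimination.

Step 4
Reactants: 4 (3R,5S)-3,5-bis[(tert-butyldimethylsilyl)oxy]cyclohexan-1-one
Product: 6 (4R,6S)-4,6-bis[(tert-butyldimethylsilyl)oxy]oxepan-2-one, via Criegee adduct 5 (not isolated)
Conditions: Sc(OTf)3 (5 mol %), chiral C2-symmetric N,N′-dioxide ligand (5 mol %), mCPBA (1.2 equiv), EtOAc, −20 °C
Reagents that add atoms: meta-chloroperoxybenzoic acid (mCPBA), OOC(=O)c1cccc(Cl)c1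
Why: The Sc(III) centre held in the chiral N,N′-dioxide activates the carbonyl of 4, the peracid adds to give Criegee adduct 5, and the α-CH2 antiperiplanar to the O–O bond shifts from C1 to oxygen with loss of 3-chlorobenzoate (Baeyer–Villiger oxidation). The closest known reaction type is the catalytic asymmetric Baeyer–Villiger desymmetrisation of meso and prochiral cyclohexanones with chiral Lewis acid/peracid systems. The seven-membered ring is not closed by a cyclisation; it arises by ring expansion of the six-membered ketone through this 1,2-shift, oxygen being inserted into the C1–C6 bond. No bond to the two carbinol carbons is made or broken: they become the (4R) and (6S) centres of 6 (C3 and C5 of the chain) only because the chiral ligand sphere decides that C6, the α-methylene attached to the (S)-configured carbinol carbon of 4, migrates, while their cis relationship stems from step 1. The selectivity required is enantiotopic-group selectivity between two methylenes of identical migratory aptitude; the substrate offers a rigid chair with both silyloxy groups equatorial and no regiochemical bias of its own, and the low temperature keeps the uncatalysed racemic pathway slow.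

Step 5
Reactants: 6 (4R,6S)-4,6-bis[(tert-butyldimethylsilyl)oxy]oxepan-2-one
Product: 7 (3R,5S)-3,5-bis[(tert-butyldimethylsilyl)oxy]-6-hydroxy-N-methoxy-N-methylhexanamide
Conditions: MeNH(OMe)·HCl, AlMe3, CH2Cl2, 0 °C → rt; aq. Rochelle salt
Reagents that add atoms: N,O-dimethylhydroxylamine hydrochloride, CNOC.Cl
Why: Weinreb aminolysis with the aluminium amide cleaves the acyl–oxygen bond of the lactone, so C1 becomes the N-methoxy-N-methylamide and C6 a free primary alcohol, the seven-membered ring having little tendency to re-close.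

Step 6
Reactants: 7 (3R,5S)-3,5-bis[(tert-butyldimethylsilyl)oxy]-6-hydroxy-N-methoxy-N-methylhexanamide
Product: 8 (3R,5S)-3,5-bis[(tert-butyldimethylsilyl)oxy]-N-methoxy-N-methyl-6-oxohexanamide
Conditions: Dess–Martin periodinane, NaHCO3, CH2Cl2, 0 °C; used crude
Reagents that add atoms: none
Why: Dess–Martin oxidation of the primary alcohol is non-basic, which should keep the α-silyloxy centre C5 of the aldehyde configurationally intact.

Step 7
Reactants: 8 (3R,5S)-3,5-bis[(tert-butyldimethylsilyl)oxy]-N-methoxy-N-methyl-6-oxohexanamide; 9 ethyltriphenylphosphonium bromide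
Product: 11 (3R,5S,6Z)-3,5-bis[(tert-butyldimethylsilyl)oxy]-N-methoxy-N-methyloct-6-enamide, via ethylidenetriphenylphosphorane 10 (not isolated)
Conditions: 9, KHMDS, THF, 0 °C; then 8, −78 → 0 °C
Reagents that add atoms: none
Why: Wittig olefination with the salt-free, non-stabilised ylide at low temperature should outpace both enolisation of the α-silyloxy aldehyde and attack on the Weinreb amide, and it gives mainly the Z-alkene, whose geometry is erased in the next step.

Step 8
Reactants: 11 (3R,5S,6Z)-3,5-bis[(tert-butyldimethylsilyl)oxy]-N-methoxy-N-methyloct-6-enamide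
Product: 12 (3R,5R)-3,5-bis[(tert-butyldimethylsilyl)oxy]-N-methoxy-N-methyloctanamide
Conditions: H2 (1 atm), 5% Pt/C, EtOAc, rt
Reagents that add atoms: none
Why: Catalytic hydrogenation over platinum saturates the disubstituted alkene with little double-bond migration or allylic C–O hydrogenolysis, and doing it while C5 carries a silyl ether avoids exposing an allylic acetate to palladium later.

Step 9
Reactants: 13 4-bromo-2-methoxyphenol
Product: 14 1-(benzyloxy)-4-bromo-2-methoxybenzene
Conditions: BnBr, K2CO3, DMF, rt
Reagents that add atoms: benzyl bromide, BrCc1ccccc1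
Why: Williamson etherification masks the phenol as a benzyl ether that tolerates Grignard formation and is removed by the final hydrogenation.

Step 10
Reactants: 12 (3R,5R)-3,5-bis[(tert-butyldimethylsilyl)oxy]-N-methoxy-N-methyloctanamide; 14 1-(benzyloxy)-4-bromo-2-methoxybenzene
Product: 16 (3R,5R)-1-[4-(benzyloxy)-3-methoxyphenyl]-3,5-bis[(tert-butyldimethylsilyl)oxy]octan-1-one, via [4-(benzyloxy)-3-methoxyphenyl]magnesium bromide 15 (not isolated)
Conditions: 14, Mg, THF, 40 °C; then 12, THF, 0 °C; sat. aq. NH4Cl
Reagents that add atoms: none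
Why: In this Weinreb ketone synthesis the aryl Grignard reagent adds once to the N-methoxy-N-methylamide, chelation holding the reaction at the ketone oxidation level until the quench.

Step 11
Reactants: 16 (3R,5R)-1-[4-(benzyloxy)-3-methoxyphenyl]-3,5-bis[(tert-butyldimethylsilyl)oxy]octan-1-one
Product: 17 (1RS,3S,5R)-1-[4-(benzyloxy)-3-methoxyphenyl]-3,5-bis[(tert-butyldimethylsilyl)oxy]octan-1-ol
Conditions: NaBH4, MeOH, 0 °C
Reagents that add atoms: none
Why: Borohydride reduction of the aryl ketone gives the benzylic alcohol as both C1 epimers, which is of no consequence, and removes the β-silyloxy ketone before it can eliminate.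

Step 12
Reactants: 17 (1RS,3S,5R)-1-[4-(benzyloxy)-3-methoxyphenyl]-3,5-bis[(tert-butyldimethylsilyl)oxy]octan-1-ol
Product: 18 (1RS,3R,5R)-1-[4-(benzyloxy)-3-methoxyphenyl]octane-1,3,5-triol
Conditions: TBAF, THF, 0 °C → rt
Reagents that add atoms: none
Why: Fluoride-mediated desilylation frees both secondary alcohols under non-acidic conditions, avoiding acid that would ionise the p-alkoxybenzylic alcohol and let the C5 hydroxyl close a 2-aryltetrahydropyran.

Step 13
Reactants: 18 (1RS,3R,5R)-1-[4-(benzyloxy)-3-methoxyphenyl]octane-1,3,5-triol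
Product: 19 (1RS,3R,5R)-1-[4-(benzyloxy)-3-methoxyphenyl]octane-1,3,5-triyl triacetate
Conditions: Ac2O, pyridine, DMAP (cat.), CH2Cl2, 0 °C → rt
Reagents that add atoms: acetic anhydride, CC(=O)OC(C)=O
Why: DMAP-catalysed acetylation esterifies all three secondary hydroxyls, installing the C3 and C5 acetates of the target and turning the C1 hydroxyl into a hydrogenolysable benzylic acetate.

Step 14
Reactants: 19 (1RS,3R,5R)-1-[4-(benzyloxy)-3-methoxyphenyl]octane-1,3,5-triyl triacetate
Product: 20 (3S,5R)-1-(4-hydroxy-3-methoxyphenyl)octane-3,5-diyl diacetate (CNP0240815.1)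
Conditions: H2 (1–3 bar), 10% Pd/C, EtOAc (1% AcOH), rt
Reagents that add atoms: none
Why: Palladium-catalysed hydrogenolysis should cleave the O-benzyl ether and the benzylic C1–OAc bond, which is activated by the para-oxygenated ring, while the unactivated alkyl acetates at C3 and C5 and their configurations are untouched.

**Compound list**

1 | phloroglucinol (benzene-1,3,5-triol) | Oc1cc(O)cc(O)c1 | starting material
2 | all-cis-cyclohexane-1,3,5-triol | O[C@H]1C[C@@H](O)C[C@@H](O)C1 | intermediate
3 | all-cis-3,5-bis[(tert-butyldimethylsilyl)oxy]cyclohexan-1-ol (meso) | O[C@H]1C[C@@H](O[Si](C)(C)C(C)(C)C)C[C@@H](O[Si](C)(C)C(C)(C)C)C1 | intermediate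
4 | (3R,5S)-3,5-bis[(tert-butyldimethylsilyl)oxy]cyclohexan-1-one (cis, meso) | O=C1C[C@H](O[Si](C)(C)C(C)(C)C)C[C@H](O[Si](C)(C)C(C)(C)C)C1 | intermediate
5 | Criegee adduct: cis-3,5-bis[(tert-butyldimethylsilyl)oxy]-1-hydroxycyclohexyl 3-chloroperoxybenzoate (scandium-bound) | OC1(OOC(=O)c2cccc(Cl)c2)C[C@H](O[Si](C)(C)C(C)(C)C)C[C@H](O[Si](C)(C)C(C)(C)C)C1 | intermediate (not isolated)
6 | (4R,6S)-4,6-bis[(tert-butyldimethylsilyl)oxy]oxepan-2-one | O=C1C[C@H](O[Si](C)(C)C(C)(C)C)C[C@H](O[Si](C)(C)C(C)(C)C)CO1 | intermediate
7 | (3R,5S)-3,5-bis[(tert-butyldimethylsilyl)oxy]-6-hydroxy-N-methoxy-N-methylhexanamide | CON(C)C(=O)C[C@H](O[Si](C)(C)C(C)(C)C)C[C@H](O[Si](C)(C)C(C)(C)C)CO | intermediate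
8 | (3R,5S)-3,5-bis[(tert-butyldimethylsilyl)oxy]-N-methoxy-N-methyl-6-oxohexanamide | CON(C)C(=O)C[C@H](O[Si](C)(C)C(C)(C)C)C[C@H](O[Si](C)(C)C(C)(C)C)C=O | intermediate
9 | ethyltriphenylphosphonium bromide | CC[P+](c1ccccc1)(c1ccccc1)c1ccccc1.[Br-] | starting material
10 | ethylidenetriphenylphosphorane | CC=P(c1ccccc1)(c1ccccc1)c1ccccc1 | intermediate (not isolated)
11 | (3R,5S,6Z)-3,5-bis[(tert-butyldimethylsilyl)oxy]-N-methoxy-N-methyloct-6-enamide | CON(C)C(=O)C[C@H](O[Si](C)(C)C(C)(C)C)C[C@H](O[Si](C)(C)C(C)(C)C)/C=C\C | intermediate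
12 | (3R,5R)-3,5-bis[(tert-butyldimethylsilyl)oxy]-N-methoxy-N-methyloctanamide | CON(C)C(=O)C[C@H](O[Si](C)(C)C(C)(C)C)C[C@H](O[Si](C)(C)C(C)(C)C)CCC | intermediate
13 | 4-bromo-2-methoxyphenol | COc1cc(Br)ccc1O | starting material
14 | 1-(benzyloxy)-4-bromo-2-methoxybenzene | COc1cc(Br)ccc1OCc1ccccc1 | intermediate
15 | [4-(benzyloxy)-3-methoxyphenyl]magnesium bromide | COc1cc([Mg]Br)ccc1OCc1ccccc1 | intermediate (not isolated)
16 | (3R,5R)-1-[4-(benzyloxy)-3-methoxyphenyl]-3,5-bis[(tert-butyldimethylsilyl)oxy]octan-1-one | O=C(C[C@H](O[Si](C)(C)C(C)(C)C)C[C@H](O[Si](C)(C)C(C)(C)C)CCC)c1ccc(OCc2ccccc2)c(OC)c1 | intermediate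
17 | (1RS,3S,5R)-1-[4-(benzyloxy)-3-methoxyphenyl]-3,5-bis[(tert-butyldimethylsilyl)oxy]octan-1-ol | OC(C[C@H](O[Si](C)(C)C(C)(C)C)C[C@H](O[Si](C)(C)C(C)(C)C)CCC)c1ccc(OCc2ccccc2)c(OC)c1 | intermediate
18 | (1RS,3R,5R)-1-[4-(benzyloxy)-3-methoxyphenyl]octane-1,3,5-triol | OC(C[C@H](O)C[C@H](O)CCC)c1ccc(OCc2ccccc2)c(OC)c1 | intermediate
19 | (1RS,3R,5R)-1-[4-(benzyloxy)-3-methoxyphenyl]octane-1,3,5-triyl triacetate | CC(=O)OC(C[C@H](OC(C)=O)C[C@H](OC(C)=O)CCC)c1ccc(OCc2ccccc2)c(OC)c1 | intermediate
20 | (3S,5R)-1-(4-hydroxy-3-methoxyphenyl)octane-3,5-diyl diacetate (CNP0240815.1) | CCC[C@H](C[C@H](CCc1ccc(O)c(OC)c1)OC(C)=O)OC(C)=O | target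

**Step count**

Total: 14 steps. Longest linear sequence: 13 steps (steps 1–8 and 10–14 from phloroglucinol; step 9 is a one-step side branch).

**Steps most likely to fail**

1. Step 4. The catalyst may distinguish the two enantiotopic α-methylenes poorly with two bulky silyloxy groups on the ring, and uncatalysed peracid oxidation may erode the enantiomeric purity further. The fallback sets out from ketone 4 and returns at hydroxy amide 7. Enantiotopic deprotonation of 4 with a chiral lithium amide (lithium bis(1-phenylethyl)amide of the appropriate antipode, LiCl, TMSCl present from the start, THF, −100 → −78 °C) should give the silyl enol ether (3S,5R)-3,5-bis[(tert-butyldimethylsilyl)oxy]-1-[(trimethylsilyl)oxy]cyclohex-1-ene F1, whose double bond lies between C1 and C6. Ozonolysis (O3, CH2Cl2/MeOH, −78 °C) with NaBH4 work-up cleaves the same C1–C6 bond and should give (3R,5S)-3,5-bis[(tert-butyldimethylsilyl)oxy]-6-hydroxyhexanoic acid F2. Coupling of F2 with MeNH(OMe)·HCl (EDC·HCl, HOBt, iPr2NEt, CH2Cl2) gives 7.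

2. Step 14. Hydrogenolysis of the benzylic C1–O bond may lag behind debenzylation, or the p-hydroxybenzylic acetate may solvolyse or eliminate on the catalyst without being reduced. The fallback sets out from triacetate 19 and returns at target 20. The hydrogenation is limited to debenzylation (Pd/C, H2, EtOAc, short contact time), which should give (1RS,3R,5R)-1-(4-hydroxy-3-methoxyphenyl)octane-1,3,5-triyl triacetate F3. The C1 acetate is then removed by ionic hydrogenation (Et3SiH, TFA, CH2Cl2, 0 °C): the p-hydroxybenzylic cation forms readily and is trapped by hydride, while the C3 and C5 acetates do not ionise.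

3. Step 7. The basic ylide may epimerise C5 of the α-silyloxy aldehyde before olefination, or attack the Weinreb amide. The fallback sets out from aldehyde 8 and returns at saturated amide 12. A non-basic Takai–Utimoto ethylidenation (CH3CHI2, CrCl2, THF, rt) should give (3R,5S,6E)-3,5-bis[(tert-butyldimethylsilyl)oxy]-N-methoxy-N-methyloct-6-enamide F4. Hydrogenation of F4 under the conditions of step 8 gives 12, the alkene geometry being irrelevant.

**Further compounds**

F1 | step 4 | (3S,5R)-3,5-bis[(tert-butyldimethylsilyl)oxy]-1-[(trimethylsilyl)oxy]cyclohex-1-ene | C[Si](C)(C)OC1=C[C@@H](O[Si](C)(C)C(C)(C)C)C[C@@H](O[Si](C)(C)C(C)(C)C)C1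
F2 | step 4 | (3R,5S)-3,5-bis[(tert-butyldimethylsilyl)oxy]-6-hydroxyhexanoic acid | OC(=O)C[C@H](O[Si](C)(C)C(C)(C)C)C[C@H](O[Si](C)(C)C(C)(C)C)CO
F3 | step 14 | (1RS,3R,5R)-1-(4-hydroxy-3-methoxyphenyl)octane-1,3,5-triyl triacetate | CC(=O)OC(C[C@H](OC(C)=O)C[C@H](OC(C)=O)CCC)c1ccc(O)c(OC)c1
F4 | step 7 | (3R,5S,6E)-3,5-bis[(tert-butyldimethylsilyl)oxy]-N-methoxy-N-methyloct-6-enamide | CON(C)C(=O)C[C@H](O[Si](C)(C)C(C)(C)C)C[C@H](O[Si](C)(C)C(C)(C)C)/C=C/C
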